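**Plan**

- Retrosynthesis: the catechol ketal is removed last. The oxepine is cut at C5a–C5, the ether at O1–C2, and the dihydrochalcone at the aryl–carbonyl bond.
- Forward: ring A is acylated, the catechol is masked, the allenyl ether is put on the hydroxyl para to the ketone, and the seven-membered ring is closed last before deprotection.
- Enabling feature (benzoxepine locants O1, C2, C3(Me)=C4, C5, C5a, C6-OH, C7-acyl, C8-OH, C9-H, C9a): O1 lies para to the C7 acyl group, so in the open ether C5a and C9 are one and the same position.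
- The C3(Me)=C4–C5 unit is what a 2-methylbuta-2,3-dienyl ether becomes when the arene adds to its CH2 terminus.
- Stereochemistry: the target has no stereocentre; the only stereo-element, the cis C3=C4 bond, is fixed by the ring closure.

Key step: step 5

Step 1
Reactants: 1 phloroglucinol (anhydrous); 2 3-(3,4-dihydroxyphenyl)propanoic acid
Product: 3 3-(3,4-dihydroxyphenyl)-1-(2,4,6-trihydroxyphenyl)propan-1-one
Conditions: 1 (1.5 equiv), BF3·OEt2 (neat), 85 °C; then 10% aq. NaOAc, rt
Reagents that add atoms: none
Why: Friedel–Crafts C-acylation of phloroglucinol by a free carboxylic acid in BF3·OEt2 is a standard way to 2,4,6-trihydroxyphenyl ketones; phloroglucinol is far more nucleophilic than the catechol ring and the first acyl group deactivates ring A, so mono-acylation should prevail.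

Step 2
Reactants: 3 3-(3,4-dihydroxyphenyl)-1-(2,4,6-trihydroxyphenyl)propan-1-one
Product: 4 3-(2,2-dimethyl-1,3-benzodioxol-5-yl)-1-(2,4,6-trihydroxyphenyl)propan-1-one
Conditions: 2,2-dimethoxypropane (5 equiv), TsOH·H2O (5 mol%), THF/toluene, reflux, condensate returned through 4 Å molecular sieves
Reagents that add atoms: 2,2-dimethoxypropane, COC(C)(C)OC
Why: Acid-catalysed transketalisation closes a five-membered benzodioxole only on the vicinal catechol pair, since the ring A hydroxyls are meta to one another and the chelated aryl ketone does not ketalise, and trapping of methanol drives the equilibrium.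

Step 3
Reactants: 5 4-chlorobut-2-yn-1-ol
Product: 6 2-methylbuta-2,3-dien-1-ol
Conditions: MeMgBr (2.4 equiv), CuI (10 mol%), Et2O, −78 °C to rt; aq. NH4Cl
Reagents that add atoms: methylmagnesium bromide, C[Mg]Br
Why: Copper-catalysed anti-SN2′ substitution of a propargylic chloride by a Grignard reagent is an established route to 2-substituted buta-2,3-dien-1-ols, the first equivalent of MeMgBr serving only to form the alkoxide.

Step 4
Reactants: 4 3-(2,2-dimethyl-1,3-benzodioxol-5-yl)-1-(2,4,6-trihydroxyphenyl)propan-1-one; 6 2-methylbuta-2,3-dien-1-ol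
Product: 7 1-{2,6-dihydroxy-4-[(2-methylbuta-2,3-dien-1-yl)oxy]phenyl}-3-(2,2-dimethyl-1,3-benzodioxol-5-yl)propan-1-one
Conditions: 6 (1.05 equiv), PPh3 (1.1 equiv), DIAD (1.1 equiv), THF, 0 °C to rt
Reagents that add atoms: none
Why: Mitsunobu etherification should select the hydroxyl para to the ketone, which is the most acidic and least hindered while the two ortho hydroxyls are hydrogen-bonded to the carbonyl group and flanked by the acyl chain, and the primary α-allenic alcohol is displaced at CH2 by SN2 with the allene untouched.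

Step 5
Reactants: 7 1-{2,6-dihydroxy-4-[(2-methylbuta-2,3-dien-1-yl)oxy]phenyl}-3-(2,2-dimethyl-1,3-benzodioxol-5-yl)propan-1-one
Product: 8 1-(6,8-dihydroxy-3-methyl-2,5-dihydro-1-benzoxepin-7-yl)-3-(2,2-dimethyl-1,3-benzodioxol-5-yl)propan-1-one
Conditions: (PhO)3PAuCl (5 mol%), AgSbF6 (5 mol%), CH2Cl2 (0.02 M), 0 °C to rt, dark
Reagents that add atoms: none
Why: Proposed new method: monovalent gold, made cationic by chloride abstraction, binds the unhindered C4=C5 bond of the allene and slips onto central C4, which gives a gold-bound allyl cation with charge at C5 and at methyl-bearing C3; C5a, activated by three oxygens, attacks C5 anti to gold (C5a–C5 forms), the arenium ion loses its proton, and this proton cleaves the C4–Au bond, leaving C3=C4 inside the ring. The closest known reaction types are the intermolecular gold-catalysed hydroarylation of 1,1-disubstituted allenes by 1,3,5-trialkoxybenzenes, which occurs at the unsubstituted allene terminus, and the intramolecular gold-catalysed hydroarylation of aryl buta-2,3-dienyl ethers, which so far closes six-membered rings through the central carbon; a seven-membered closure of this kind is without precedent. The oxepine closes in the 7-endo mode, with all three allene carbons in the new ring, and no stereocentre arises; the ring fixes the C3=C4 bond as cis. The step needs attack at C5 in preference to C4 (chromene) and C3 (dihydrobenzofuran with a quaternary carbon): the methyl group at C3 stabilises the allyl cation form in which C4 carries gold and is no longer electrophilic, the electron-poor phosphite ligand and the SbF6 counter-ion push the complex towards that form, C3 is crowded and only two atoms away from the ring, and the oxygen on C2 lowers the share of charge at C3. Ring A of 7 is symmetric, so both carbons ortho to the ether are the same and the arene offers no choice; dilution keeps the reaction intramolecular.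

Step 6
Reactants: 8 1-(6,8-dihydroxy-3-methyl-2,5-dihydro-1-benzoxepin-7-yl)-3-(2,2-dimethyl-1,3-benzodioxol-5-yl)propan-1-one
Product: 9 3-(3,4-dihydroxyphenyl)-1-(6,8-dihydroxy-3-methyl-2,5-dihydro-1-benzoxepin-7-yl)propan-1-one (target)
Conditions: TFA/H2O (9:1), 0 °C to rt, short contact time; evaporation with toluene
Reagents that add atoms: none
Why: Acid hydrolysis of the catechol isopropylidene ketal (acetal cleavage) frees both phenols, while the ring alkene is slowed towards protonation by the allylic oxygen on C2, so that low temperature and a short contact time should leave the dihydrooxepine intact.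

**Compound list**

1 | phloroglucinol | Oc1cc(O)cc(O)c1 | starting material
2 | 3-(3,4-dihydroxyphenyl)propanoic acid | OC(=O)CCc1ccc(O)c(O)c1 | starting material
3 | 3-(3,4-dihydroxyphenyl)-1-(2,4,6-trihydroxyphenyl)propan-1-one | O=C(CCc1ccc(O)c(O)c1)c1c(O)cc(O)cc1O | intermediate
4 | 3-(2,2-dimethyl-1,3-benzodioxol-5-yl)-1-(2,4,6-trihydroxyphenyl)propan-1-one | O=C(CCc1ccc2OC(C)(C)Oc2c1)c1c(O)cc(O)cc1O | intermediate
5 | 4-chlorobut-2-yn-1-ol | OCC#CCCl | starting material
6 | 2-methylbuta-2,3-dien-1-ol | C=C=C(C)CO | intermediate
7 | 1-{2,6-dihydroxy-4-[(2-methylbuta-2,3-dien-1-yl)oxy]phenyl}-3-(2,2-dimethyl-1,3-benzodioxol-5-yl)propan-1-one | C=C=C(C)COc1cc(O)c(C(=O)CCc2ccc3OC(C)(C)Oc3c2)c(O)c1 | intermediate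
8 | 1-(6,8-dihydroxy-3-methyl-2,5-dihydro-1-benzoxepin-7-yl)-3-(2,2-dimethyl-1,3-benzodioxol-5-yl)propan-1-one | CC1=CCc2c(cc(O)c(C(=O)CCc3ccc4OC(C)(C)Oc4c3)c2O)OC1 | intermediate
9 | 3-(3,4-dihydroxyphenyl)-1-(6,8-dihydroxy-3-methyl-2,5-dihydro-1-benzoxepin-7-yl)propan-1-one | CC1=CCc2c(cc(O)c(C(=O)CCc3ccc(O)c(O)c3)c2O)OC1 | target

**Step count**

Total: 6 steps. Longest linear sequence: 5 steps (steps 1, 2, 4, 5, 6, from phloroglucinol); step 3 is a one-step side branch.

**Steps most likely to fail**

1. Step 5. The closure may take another course: addition of the arene to central C4 (six-membered ring) or to C3, a gold-promoted Claisen-type shift of the ether, or migration of the new double bond under the acidic catalyst. The fallback uses known chemistry only, sets out from 4 and comes back at 8. The para hydroxyl of 4 is alkylated with allyl bromide (K2CO3, acetone) to give 1-[4-(allyloxy)-2,6-dihydroxyphenyl]-3-(2,2-dimethyl-1,3-benzodioxol-5-yl)propan-1-one F1. An aromatic Claisen rearrangement (N,N-diethylaniline, 190 °C) moves the allyl group to one of the two equivalent ortho carbons and gives 1-(3-allyl-2,4,6-trihydroxyphenyl)-3-(2,2-dimethyl-1,3-benzodioxol-5-yl)propan-1-one F2. The regenerated para hydroxyl is alkylated with 3-bromo-2-methylpropene (K2CO3, acetone) to give 1-{3-allyl-2,6-dihydroxy-4-[(2-methylallyl)oxy]phenyl}-3-(2,2-dimethyl-1,3-benzodioxol-5-yl)propan-1-one F3. Ring-closing metathesis with second-generation Grubbs catalyst (CH2Cl2, 40 °C) then forms the C3=C4 bond and delivers 8.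

2. Step 4. Site selectivity may be lost: etherification at a chelated ortho hydroxyl or at two hydroxyls, or SN2′ delivery of the phenol to the allene terminus. The fallback sets out from 6 and 4 and comes back at 7. Alcohol 6 is converted (MsCl, Et3N, CH2Cl2, −20 °C) into 2-methylbuta-2,3-dien-1-yl methanesulfonate F4. A Williamson etherification of 4 with one equivalent of K2CO3 in acetone at rt then relies on the weak base deprotonating only the vinylogous-acid hydroxyl para to the ketone, and gives 7.

3. Step 2. The ketalisation may stall at an unfavourable equilibrium, or the oxocarbenium ion may attack the electron-rich ring A. The fallback sets out from 3 and comes back at 9. It replaces the acid-catalysed equilibrium by an irreversible, base-mediated double O-alkylation that only a vicinal diol can complete. Ph2CCl2 and K2CO3 in MeCN give 3-(2,2-diphenyl-1,3-benzodioxol-5-yl)-1-(2,4,6-trihydroxyphenyl)propan-1-one F5. The conditions of step 4 with 6 then give 1-{2,6-dihydroxy-4-[(2-methylbuta-2,3-dien-1-yl)oxy]phenyl}-3-(2,2-diphenyl-1,3-benzodioxol-5-yl)propan-1-one F6. The conditions of step 5 give 1-(6,8-dihydroxy-3-methyl-2,5-dihydro-1-benzoxepin-7-yl)-3-(2,2-diphenyl-1,3-benzodioxol-5-yl)propan-1-one F7. AcOH/H2O (4:1) at 80 °C removes the diphenylmethylene ketal and gives 9.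

**Further compounds**

F1 | step 5 | 1-[4-(allyloxy)-2,6-dihydroxyphenyl]-3-(2,2-dimethyl-1,3-benzodioxol-5-yl)propan-1-one | C=CCOc1cc(O)c(C(=O)CCc2ccc3OC(C)(C)Oc3c2)c(O)c1
F2 | step 5 | 1-(3-allyl-2,4,6-trihydroxyphenyl)-3-(2,2-dimethyl-1,3-benzodioxol-5-yl)propan-1-one | C=CCc1c(O)cc(O)c(C(=O)CCc2ccc3OC(C)(C)Oc3c2)c1O
F3 | step 5 | 1-{3-allyl-2,6-dihydroxy-4-[(2-methylallyl)oxy]phenyl}-3-(2,2-dimethyl-1,3-benzodioxol-5-yl)propan-1-one | C=CCc1c(OCC(C)=C)cc(O)c(C(=O)CCc2ccc3OC(C)(C)Oc3c2)c1O
F4 | step 4 | 2-methylbuta-2,3-dien-1-yl methanesulfonate | C=C=C(C)COS(C)(=O)=O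
F5 | step 2 | 3-(2,2-diphenyl-1,3-benzodioxol-5-yl)-1-(2,4,6-trihydroxyphenyl)propan-1-one | O=C(CCc1ccc2OC(c3ccccc3)(c3ccccc3)Oc2c1)c1c(O)cc(O)cc1O
F6 | step 2 | 1-{2,6-dihydroxy-4-[(2-methylbuta-2,3-dien-1-yl)oxy]phenyl}-3-(2,2-diphenyl-1,3-benzodioxol-5-yl)propan-1-one | C=C=C(C)COc1cc(O)c(C(=O)CCc2ccc3OC(c4ccccc4)(c4ccccc4)Oc3c2)c(O)c1
F7 | step 2 | 1-(6,8-dihydroxy-3-methyl-2,5-dihydro-1-benzoxepin-7-yl)-3-(2,2-diphenyl-1,3-benzodioxol-5-yl)propan-1-one | CC1=CCc2c(cc(O)c(C(=O)CCc3ccc4OC(c5ccccc5)(c5ccccc5)Oc4c3)c2O)OC1
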